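L.D, the product, is counted here together with X, its form in the second phase, and a short meeting sat on how much of the two stands in this flask at the end of the run.

L 0.23 M; E 0.230 M; time 2.0 min; volume of the second phase over the first 2.0

- amounts and yields of L.D count X too
- in the second phase: E, X; everything else is in the first
- charges count per volume of the first phase; a concentration in a rate is the amount of a species over the volume of its own phase; every rate counts per litre of the first phase
- run time (flask): 2.0 min

- the L.D and X together standing at 2.0 min, as a percentage of the L charged
- the change that raises the amount of L.D and X together at 2.0 min, in percent of the L charged most ("none" if none brings more than 2 percentage points) (Friday's / Wednesday's / Saturday's / none)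
- amount of L.D and X together at 2.0 min, in percent of the L charged, after Wednesday's

- Friday's: doubling the amount of E, all else as stated
- Wednesday's: doubling the transfer coefficient of step 3, all else as stated
- Saturday's: doubling the transfer coefficient of step 1, all else as stated

    D ⇌ E, rate k1*([D] - [E]/K1) per volume of the first phase (K1 = 3.0, k1 = 0.24 s⁻¹)
    L + D → L.D (k2 = 6.1 L mol⁻¹ s⁻¹)
    L.D ⇌ X, rate k3*([L.D] - [X]/K3) per volume of the first phase (K3 = 11, k3 = 0.022 s⁻¹)
    L.D → Q (k4 = 0.0047 s⁻¹)
    L ⇌ Z (K5 = 0.34, k5 = 0.0014 s⁻¹)
    L.D → G (k6 = 0.021 s⁻¹)

The first speaker reported that E lies in the second phase and reaches the first as D, where L takes it up to give L.D. L.D then passes into X or falls to Q and G, while L also drifts to Z. He argued that, with c(D) low, the transfer coefficient is divided by the partition ratio and the volume ratio, so E leaves with a constant of 0.0400 s⁻¹, a lifetime of 25.0 s. The second speaker feared that D might pile up. He was answered that at the start D lasts 0.713 s against L, far shorter than that lifetime, so the crossing of E is the rate-limiting step at the start.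

The chair asked what becomes of L.D. The meeting took the escape share, the transfer coefficient of L.D into X over the sum of that coefficient and the two loss constants, 46.1%, a selectivity that does not depend on c(L.D). The way back from X was set aside, its coefficient being divided by 22.0.

My own reckoning replaces the curve of L by its mean. The charges of L and E are equal, so I let L fall with E, which gives a mean of 0.207 of the charge over the run. Z then takes 3.47%, and the rest through the escape share gives 44.5%. After Wednesday's the share becomes 63.1%, which gives 60.9%. Were the mean twice as large, the first figure would fall by just 1.6 percentage points, so the error of the mean matters little.

The forecast stood lower than my figures: 41%, then 52% after Wednesday's, whose doubled transfer “shifts that split strongly towards X”.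

The simulation gives 42.6% and 55.4% after Wednesday's, which gains 13 points, against 1.8 points for Friday's and 0.33 points for Saturday's.

In this flask L.D is lost at 0.0257 s⁻¹, faster than it passes into X at 0.022 s⁻¹. Wednesday's doubled coefficient of 0.0440 s⁻¹ overtakes that same loss. Applied to the L neither left nor held as Z at the asked time, the escape share gives 41.9% here. The neighbour charged with 0.58 M of L keeps 52.6% as L and 8.32% as Z, so the same share gives 18.0%, and that flask holds 18.2%.

Its constants were chosen freely; no experiment stands behind them.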